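**Retrosynthetic overview**

- Both benzene rings are bought with their bromines in place; no ring is formed, and the one strategic bond is the diaryl ether C–O bond.
- That bond links a phenolic oxygen to an arene carbon, two natively nucleophilic centres. Ring B is therefore brought in with reversed polarity as an aryl cation equivalent: a (2,4-dibromophenyl)(2,4,6-trimethoxyphenyl)iodonium salt made from 2,4-dibromo-1-iodobenzene.
- The partner is unprotected 3,4-dibromocatechol, arylated as its dianion at the oxygen remote from bromine (more basic, less hindered); this removes every protecting-group step.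
- The catechol comes from 2,3-dibromophenol by chelation-controlled ortho-formylation and Dakin oxidation, which fixes the 1,2,3,4-substitution pattern of ring A.

Assumption: the target has no stereocentre and is achiral, so the "single enantiomer" is the compound itself and no stereocontrol is needed.

**Route**

Step 1
Reactants: 1 2,3-dibromophenol
Product: 3 3,4-dibromo-2-hydroxybenzaldehyde, via 2,3-dibromo-6-(hydroxymethyl)phenol 2 (not isolated)
Conditions: MgCl2 (2 equiv), Et3N (2 equiv), (CH2O)n (3 equiv), THF, reflux, 4 h; then 1 M HCl
Reagents that add atoms: paraformaldehyde (formaldehyde), C=O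
Why: Magnesium-phenoxide-directed ortho-formylation (Casiraghi–Skattebøl type): the aryloxymagnesium chloride delivers formaldehyde through a six-membered chelate to the only free ortho carbon, and a second formaldehyde oxidises the benzylic magnesium alkoxide 2 by hydride transfer (Oppenauer type), while the aryl bromides are inert.

Step 2
Reactants: 3 3,4-dibromo-2-hydroxybenzaldehyde
Product: 5 3,4-dibromobenzene-1,2-diol, via 3,4-dibromo-2-hydroxyphenyl formate 4 (not isolated)
Conditions: 30% aq H2O2 (1.2 equiv), NaOH (2.2 equiv), H2O–THF, 0 °C to rt, N2; then aq HCl
Reagents that add atoms: hydrogen peroxide, OO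
Why: Dakin oxidation: hydroperoxide adds to the aldehyde, the ring activated by the ortho-phenoxide migrates to oxygen (Baeyer–Villiger-type shift) and formate 4 is saponified in the flask, so the formyl carbon is exchanged for the second hydroxyl exactly where it was installed.

Step 3
Reactants: 6 2,4-dibromo-1-iodobenzene; 7 1,3,5-trimethoxybenzene
Product: 9 (2,4-dibromophenyl)(2,4,6-trimethoxyphenyl)iodonium tosylate, via 2,4-dibromo-1-[hydroxy(tosyloxy)iodo]benzene 8 (not isolated)
Conditions: mCPBA (1.1 equiv), TsOH·H2O (1.1 equiv), MeCN, 77 °C, 30 min; then 7 (1.05 equiv), 77 °C, 10 min; Et2O trituration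
Reagents that add atoms: p-toluenesulfonic acid monohydrate, Cc1ccc(cc1)S(=O)(=O)O.O
Why: One-pot diaryliodonium synthesis: mCPBA/TsOH oxidise the aryl iodide to the Koser-type trivalent-iodine species 8, which undergoes electrophilic aromatic substitution on the very electron-rich 7 to give a bench-stable aryl cation equivalent whose trimethoxyphenyl group is a non-transferable dummy ligand.

Step 4
Reactants: 5 3,4-dibromobenzene-1,2-diol; 9 (2,4-dibromophenyl)(2,4,6-trimethoxyphenyl)iodonium tosylate
Product: 11 2,3-dibromo-6-(2,4-dibromophenoxy)phenol, via dipotassium 3,4-dibromocatecholate 10 (not isolated)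
Conditions: KOt-Bu (2.0 equiv), THF–DMF 4:1, 0 °C, Ar, 15 min; then 9 (1.0 equiv), 0 °C to rt, 3 h; then aq HCl
Reagents that add atoms: none
Why: Proposed new method: site-selective mono-O-arylation of an unprotected catechol dianion by a diaryliodonium salt, reasoned as follows: of the two phenoxides in 10 the one remote from bromine is the conjugate base of the weaker acid and is unhindered, so it exchanges onto trivalent iodine and undergoes ligand coupling at the ipso carbon of the electron-poor, ortho-substituted 2,4-dibromophenyl ligand (the trimethoxyphenyl ligand stays on iodine), which delivers an arene carbon as an aryl cation equivalent to an oxygen nucleophile and so unites two natively nucleophilic partners, while the remaining bromine-flanked phenoxide is too hindered and too weakly nucleophilic to react again; the closest known reaction types are the metal-free O-arylation of phenoxides with aryl(2,4,6-trimethoxyphenyl)iodonium salts and the selective O-alkylation of catechol dianions at the less acidic hydroxyl.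

**Compound list**

1 | 2,3-dibromophenol | Oc1cccc(Br)c1Br | starting material
2 | 2,3-dibromo-6-(hydroxymethyl)phenol (present as its magnesium phenoxide, drawn neutral) | OCc1ccc(Br)c(Br)c1O | intermediate
3 | 3,4-dibromo-2-hydroxybenzaldehyde | O=Cc1ccc(Br)c(Br)c1O | intermediate
4 | 3,4-dibromo-2-hydroxyphenyl formate (present as its sodium phenoxide, drawn neutral) | O=COc1ccc(Br)c(Br)c1O | intermediate
5 | 3,4-dibromobenzene-1,2-diol (3,4-dibromocatechol) | Oc1ccc(Br)c(Br)c1O | intermediate
6 | 2,4-dibromo-1-iodobenzene | Brc1ccc(I)c(Br)c1 | starting material
7 | 1,3,5-trimethoxybenzene | COc1cc(OC)cc(OC)c1 | starting material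
8 | 2,4-dibromo-1-[hydroxy(tosyloxy)iodo]benzene | OI(OS(=O)(=O)c1ccc(C)cc1)c1ccc(Br)cc1Br | intermediate
9 | (2,4-dibromophenyl)(2,4,6-trimethoxyphenyl)iodonium tosylate | COc1cc(OC)c([I+]c2ccc(Br)cc2Br)c(OC)c1.Cc1ccc(cc1)S(=O)(=O)[O-] | intermediate
10 | dipotassium 3,4-dibromocatecholate | [K+].[K+].[O-]c1ccc(Br)c(Br)c1[O-] | intermediate
11 | 2,3-dibromo-6-(2,4-dibromophenoxy)phenol | Oc1c(Oc2ccc(Br)cc2Br)ccc(Br)c1Br | target

**Totals and risks**

Total step count: 4. Longest linear sequence: 3 steps (1 → 3 → 5 → 11); step 3 is a one-step side branch.

Most likely to fail, first: step 4. The dianion could be arylated at the wrong oxygen or twice, or could transfer an electron to the iodonium salt and end as quinone. The fallback sets out from 3 and comes back at 11, and it fixes the site by protection instead of by dianion reactivity. Methylation of 3 (MeI, K2CO3, acetone) gives 3,4-dibromo-2-methoxybenzaldehyde F1. Baeyer–Villiger oxidation (mCPBA, CH2Cl2) and saponification of the formate (KOH, MeOH–H2O) give 3,4-dibromo-2-methoxyphenol F2, in which only the oxygen that must carry the aryl group is free. Arylation of F2 with 9 (KOt-Bu, THF, rt) gives 1,2-dibromo-4-(2,4-dibromophenoxy)-3-methoxybenzene F3. BBr3 (CH2Cl2, −78 °C to 0 °C) then cleaves the methyl ether, leaves the diaryl ether intact and gives 11.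

Second: step 2. Alkaline peroxide may over-oxidise the catechol once it forms. The fallback sets out from 1 and comes back at 5, and it replaces the formylation/Dakin pair by direct ortho-oxygenation. Benzeneseleninic anhydride (THF, 50 °C) converts 1, through O-selenination and a [2,3]-shift to the free ortho carbon, into 3,4-dibromocyclohexa-3,5-diene-1,2-dione F4. This is reduced without isolation with aqueous Na2S2O4 to 5, so the catechol never meets peroxide.

Third: step 3. Oxidation of the electron-poor, ortho-substituted aryl iodide may be slow, or trimethoxybenzene may be oxidised instead of arylated. The fallback sets out from 6 and comes back at 11, and it gives up the dummy-ligand design for a symmetrical salt. Treatment of 6 with mCPBA and TfOH in CH2Cl2 (0 °C to rt) in the presence of 1,3-dibromobenzene, which is attacked para to one bromine, gives bis(2,4-dibromophenyl)iodonium trifluoromethanesulfonate F5. F5 replaces 9 under the conditions of step 4 and delivers 11, with 6 returned as the leaving group.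

**Further compounds**

F1 | step 4 | 3,4-dibromo-2-methoxybenzaldehyde | COc1c(C=O)ccc(Br)c1Br
F2 | step 4 | 3,4-dibromo-2-methoxyphenol | COc1c(O)ccc(Br)c1Br
F3 | step 4 | 1,2-dibromo-4-(2,4-dibromophenoxy)-3-methoxybenzene | COc1c(Oc2ccc(Br)cc2Br)ccc(Br)c1Br
F4 | step 2 | 3,4-dibromocyclohexa-3,5-diene-1,2-dione | O=C1C=CC(Br)=C(Br)C1=O
F5 | step 3 | bis(2,4-dibromophenyl)iodonium trifluoromethanesulfonate | Brc1ccc([I+]c2ccc(Br)cc2Br)c(Br)c1.[O-]S(=O)(=O)C(F)(F)F
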